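The route rests on closing the pyran ring at C3–C4. C4 is a benzylic carbon ortho to O1 on ring A and C3 carries ring B, so the bond can be born as the C3=C4 alkene of a 3-aryl-2H-chromene. In one flask a ring-A salicyl phosphonium salt is O-alkylated (O1–C2) by a ring-B phenacyl bromide and the ylide at C4 then closes the ring onto the C3 ketone by intramolecular Wittig olefination. The flat alkene is reduced by iridium-catalysed asymmetric hydrogenation, which sets C3 as S. The 1,1-dimethylallyl group at C5' comes last, from Claisen rearrangement of the 4'-O-prenyl ether.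

Key step: step 8

Remark: isoflavan numbering is used (pyran ring O1, C2, C3, C4; ring A C4a–C8a; ring B C1'–C6'). OTs/tosyloxy = 4-methylbenzenesulfonyloxy; cod = 1,5-cyclooctadiene; tBu-PHOX = 4-tert-butyl-2-[2-(diphenylphosphino)phenyl]-4,5-dihydrooxazole; BArF = tetrakis[3,5-bis(trifluoromethyl)phenyl]borate.
Assumption: the ligand antipode that gives 3S in step 9 is fixed in a small screen of the two commercial antipodes; the route is written for that antipode.

Step 1
Reactants: 1 2,4-dihydroxybenzaldehyde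
Product: 2 2-hydroxy-4-(tosyloxy)benzaldehyde
Conditions: TsCl (1.0 equiv), K2CO3, acetone, 0 °C → rt
Reagents that add atoms: 4-toluenesulfonyl chloride, Cc1ccc(cc1)S(=O)(=O)Cl
Why: Site-selective phenol sulfonylation: the 4-OH is free and acidic while the 2-OH is held in a hydrogen bond to the formyl group, so only O7 of the later ring A should be capped.

Step 2
Reactants: 2 2-hydroxy-4-(tosyloxy)benzaldehyde
Product: 3 2-hydroxy-4-(tosyloxy)benzyl alcohol
Conditions: NaBH4, THF/MeOH, 0 °C
Reagents that add atoms: none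
Why: Borohydride reduction of an aryl aldehyde, to which the aryl sulfonate is inert.

Step 3
Reactants: 3 2-hydroxy-4-(tosyloxy)benzyl alcohol
Product: 4 [2-hydroxy-4-(tosyloxy)benzyl]triphenylphosphonium bromide
Conditions: PPh3·HBr, MeCN, reflux
Reagents that add atoms: triphenylphosphine hydrobromide, c1ccc(cc1)[PH+](c1ccccc1)c1ccccc1.[Br-]
Why: Acid-promoted ionisation of the ortho-hydroxybenzyl alcohol (ortho-quinone methide or benzylic cation) and capture by PPh3, the standard access to (2-hydroxybenzyl)phosphonium salts; the sulfonate tolerates HBr.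

Step 4
Reactants: 5 1-(2,3,4-trihydroxyphenyl)ethan-1-one
Product: 6 1-[4-(benzyloxy)-2,3-dihydroxyphenyl]ethan-1-one
Conditions: BnBr (1.0 equiv), NaHCO3, NaI (cat.), DMF, 40 °C
Reagents that add atoms: benzyl bromide, BrCc1ccccc1
Why: Williamson mono-alkylation with a weak base goes to the most acidic phenol, the 4-OH para to the acetyl group, because the 2-OH is chelated to the ketone and the 3-OH is not conjugated to it.

Step 5
Reactants: 6 1-[4-(benzyloxy)-2,3-dihydroxyphenyl]ethan-1-one
Product: 7 1-[4-(benzyloxy)-2-hydroxy-3-(tosyloxy)phenyl]ethan-1-one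
Conditions: TsCl (1.05 equiv), Et3N, CH2Cl2, 0 °C
Reagents that add atoms: 4-toluenesulfonyl chloride, Cc1ccc(cc1)S(=O)(=O)Cl
Why: Phenol sulfonylation at the free 3-OH; the 2-OH is tied up in the hydrogen bond to the acetyl carbonyl and is the last hydroxyl of this triad to react.

Step 6
Reactants: 7 1-[4-(benzyloxy)-2-hydroxy-3-(tosyloxy)phenyl]ethan-1-one
Product: 8 1-[4-(benzyloxy)-2-methoxy-3-(tosyloxy)phenyl]ethan-1-one
Conditions: MeI, K2CO3, DMF, 50 °C
Reagents that add atoms: iodomethane, CI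
Why: Williamson methylation of the remaining chelated phenol under forcing conditions fixes the 2'-OMe; the 2-phenoxide is the conjugated, more stable anion, so sulfonyl transfer from O3 is not expected.

Step 7
Reactants: 8 1-[4-(benzyloxy)-2-methoxy-3-(tosyloxy)phenyl]ethan-1-one
Product: 9 2-bromo-1-[4-(benzyloxy)-2-methoxy-3-(tosyloxy)phenyl]ethan-1-one
Conditions: CuBr2 (2.1 equiv), EtOAc/CHCl3, reflux
Reagents that add atoms: copper dibromide, Br[Cu]Br
Why: α-Bromination of an aryl methyl ketone through its enol with CuBr2, which should spare the ring because the acetyl and sulfonate groups deactivate it.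

Step 8
Reactants: 4 [2-hydroxy-4-(tosyloxy)benzyl]triphenylphosphonium bromide; 9 2-bromo-1-[4-(benzyloxy)-2-methoxy-3-(tosyloxy)phenyl]ethan-1-one
Product: 11 7-(tosyloxy)-3-[4-(benzyloxy)-2-methoxy-3-(tosyloxy)phenyl]-2H-chromene, via O-phenacyl phosphonium bromide 10 (not isolated)
Conditions: K2CO3 (1.1 equiv), DMF, rt; then KOt-Bu (1.1 equiv), 0 °C → rt
Reagents that add atoms: none
Why: K2CO3 deprotonates the phenol of 4 and the phenoxide displaces bromide from 9 by SN2 to lay the O1–C2 ether (10); KOt-Bu then removes a P–CH2 proton, and the semi-stabilised ylide carbon C4 adds to the ring-B ketone carbon C3 to give an oxaphosphetane that collapses to the C3=C4 alkene and Ph3PO. The closest known reaction type is the intramolecular Wittig olefination of ortho-oxygenated benzylphosphonium ylides onto a tethered carbonyl, as used for benzofurans and 2H-chromenes. The pyran ring closes by 6-exo-trig addition of C4 to the exocyclic C=O. No stereocentre is formed: C3 becomes a prochiral sp2 carbon in a ring that can hold only the cis alkene, and its configuration is set in step 9. The step needs O- over C-alkylation and ylide formation over ketone enolisation; the mild carbonate base in the first stage, the higher acidity of the P–CH2 protons compared with the ArO–CH2–C=O protons, and the six-membered transition state should secure these. The ortho-methoxy group hinders the ketone, which the intramolecular setting is meant to offset, with gentle warming if needed.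

Step 9
Reactants: 11 7-(tosyloxy)-3-[4-(benzyloxy)-2-methoxy-3-(tosyloxy)phenyl]-2H-chromene
Product: 12 (3S)-7-(tosyloxy)-3-[4-(benzyloxy)-2-methoxy-3-(tosyloxy)phenyl]chroman
Conditions: [Ir(cod)(tBu-PHOX)]BArF (2 mol %), H2 (50 bar), CH2Cl2, rt
Reagents that add atoms: none
Why: Asymmetric hydrogenation of a trisubstituted aryl alkene with an iridium phosphine-oxazoline catalyst, which needs no directing group; the chiral ligand pocket selects the face of C3=C4, so C3 is set as S under catalyst control, and the bis-sulfonate should be crystalline enough to upgrade the ee.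

Step 10
Reactants: 12 (3S)-7-(tosyloxy)-3-[4-(benzyloxy)-2-methoxy-3-(tosyloxy)phenyl]chroman
Product: 13 (3S)-7-(tosyloxy)-3-[4-hydroxy-2-methoxy-3-(tosyloxy)phenyl]chroman
Conditions: H2 (1 atm), Pd/C, EtOAc/MeOH, rt
Reagents that add atoms: none
Why: Hydrogenolysis of the benzyl ether frees only the 4'-OH; aryl sulfonates and the non-acidic C3 stereocentre are untouched.

Step 11
Reactants: 13 (3S)-7-(tosyloxy)-3-[4-hydroxy-2-methoxy-3-(tosyloxy)phenyl]chroman
Product: 14 (3S)-7-(tosyloxy)-3-[2-methoxy-4-(3-methylbut-2-enyloxy)-3-(tosyloxy)phenyl]chroman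
Conditions: prenyl bromide, K2CO3, acetone, rt
Reagents that add atoms: 1-bromo-3-methylbut-2-ene, CC(C)=CCBr
Why: Williamson O-allylation of the only free phenol; it is run at room temperature so that alkylation outpaces any sulfonyl transfer from O3' to O4'.

Step 12
Reactants: 14 (3S)-7-(tosyloxy)-3-[2-methoxy-4-(3-methylbut-2-enyloxy)-3-(tosyloxy)phenyl]chroman
Product: 15 (3S)-7-(tosyloxy)-3-[4-hydroxy-2-methoxy-5-(2-methylbut-3-en-2-yl)-3-(tosyloxy)phenyl]chroman
Conditions: N,N-diethylaniline, 190 °C, sealed tube, Ar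
Reagents that add atoms: none
Why: Aromatic Claisen rearrangement: the [3,3] shift of the aryl prenyl ether delivers the tertiary allyl terminus to C5', the only free ortho position (C3' carries OTs, the para position C1' is substituted), and tautomerisation gives the phenol.

Step 13
Reactants: 15 (3S)-7-(tosyloxy)-3-[4-hydroxy-2-methoxy-5-(2-methylbut-3-en-2-yl)-3-(tosyloxy)phenyl]chroman
Product: 16 (3S)-3-[3,4-dihydroxy-2-methoxy-5-(2-methylbut-3-en-2-yl)phenyl]chroman-7-ol
Conditions: KOH (excess), 1,4-dioxane/H2O (degassed), 90 °C, Ar; then 1 M HCl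
Reagents that add atoms: none
Why: Hydroxide attacks sulfur of both aryl sulfonates (sulfonate ester hydrolysis) in an alcohol-free medium, so no alkyl tosylate can form and O-alkylate the product; the terminal alkene, the methyl ether and C3 are inert to base, and air is excluded to protect the catechol.

Compound list
1 | 2,4-dihydroxybenzaldehyde | O=Cc1ccc(O)cc1O | starting material
2 | 2-hydroxy-4-(tosyloxy)benzaldehyde | O=Cc1ccc(OS(=O)(=O)c2ccc(C)cc2)cc1O | intermediate
3 | 2-hydroxy-4-(tosyloxy)benzyl alcohol | OCc1ccc(OS(=O)(=O)c2ccc(C)cc2)cc1O | intermediate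
4 | [2-hydroxy-4-(tosyloxy)benzyl]triphenylphosphonium bromide | Cc1ccc(cc1)S(=O)(=O)Oc1ccc(C[P+](c2ccccc2)(c2ccccc2)c2ccccc2)c(O)c1.[Br-] | intermediate
5 | 1-(2,3,4-trihydroxyphenyl)ethan-1-one | CC(=O)c1ccc(O)c(O)c1O | starting material
6 | 1-[4-(benzyloxy)-2,3-dihydroxyphenyl]ethan-1-one | CC(=O)c1ccc(OCc2ccccc2)c(O)c1O | intermediate
7 | 1-[4-(benzyloxy)-2-hydroxy-3-(tosyloxy)phenyl]ethan-1-one | CC(=O)c1ccc(OCc2ccccc2)c(OS(=O)(=O)c2ccc(C)cc2)c1O | intermediate
8 | 1-[4-(benzyloxy)-2-methoxy-3-(tosyloxy)phenyl]ethan-1-one | CC(=O)c1ccc(OCc2ccccc2)c(OS(=O)(=O)c2ccc(C)cc2)c1OC | intermediate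
9 | 2-bromo-1-[4-(benzyloxy)-2-methoxy-3-(tosyloxy)phenyl]ethan-1-one | BrCC(=O)c1ccc(OCc2ccccc2)c(OS(=O)(=O)c2ccc(C)cc2)c1OC | intermediate
10 | {2-[2-(4-(benzyloxy)-2-methoxy-3-(tosyloxy)phenyl)-2-oxoethoxy]-4-(tosyloxy)benzyl}triphenylphosphonium bromide (formed in the flask in step 8) | Cc1ccc(cc1)S(=O)(=O)Oc1ccc(C[P+](c2ccccc2)(c2ccccc2)c2ccccc2)c(OCC(=O)c2ccc(OCc3ccccc3)c(OS(=O)(=O)c3ccc(C)cc3)c2OC)c1.[Br-] | intermediate
11 | 7-(tosyloxy)-3-[4-(benzyloxy)-2-methoxy-3-(tosyloxy)phenyl]-2H-chromene | Cc1ccc(cc1)S(=O)(=O)Oc1ccc2C=C(COc2c1)c1ccc(OCc2ccccc2)c(OS(=O)(=O)c2ccc(C)cc2)c1OC | intermediate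
12 | (3S)-7-(tosyloxy)-3-[4-(benzyloxy)-2-methoxy-3-(tosyloxy)phenyl]chroman | c1cc([C@H]2COc3cc(OS(=O)(=O)c4ccc(C)cc4)ccc3C2)c(OC)c(OS(=O)(=O)c2ccc(C)cc2)c1OCc1ccccc1 | intermediate
13 | (3S)-7-(tosyloxy)-3-[4-hydroxy-2-methoxy-3-(tosyloxy)phenyl]chroman | c1cc([C@H]2COc3cc(OS(=O)(=O)c4ccc(C)cc4)ccc3C2)c(OC)c(OS(=O)(=O)c2ccc(C)cc2)c1O | intermediate
14 | (3S)-7-(tosyloxy)-3-[2-methoxy-4-(3-methylbut-2-enyloxy)-3-(tosyloxy)phenyl]chroman | c1cc([C@H]2COc3cc(OS(=O)(=O)c4ccc(C)cc4)ccc3C2)c(OC)c(OS(=O)(=O)c2ccc(C)cc2)c1OCC=C(C)C | intermediate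
15 | (3S)-7-(tosyloxy)-3-[4-hydroxy-2-methoxy-5-(2-methylbut-3-en-2-yl)-3-(tosyloxy)phenyl]chroman | C=CC(C)(C)c1cc([C@H]2COc3cc(OS(=O)(=O)c4ccc(C)cc4)ccc3C2)c(OC)c(OS(=O)(=O)c2ccc(C)cc2)c1O | intermediate
16 | (3S)-3-[3,4-dihydroxy-2-methoxy-5-(2-methylbut-3-en-2-yl)phenyl]chroman-7-ol | C=CC(C)(C)c1cc([C@H]2COc3cc(O)ccc3C2)c(OC)c(O)c1O | target

Total steps: 13. Longest linear sequence: 10 steps (5 → 16, steps 4–13); the ring-A branch (steps 1–3) joins at step 8.

Steps most likely to fail

Step 8. The ylide may add too slowly to the hindered ortho-methoxy aryl ketone, so that ketone enolisation or C-alkylation of the ylide takes over and the ring does not close. The fallback closes the same C3=C4 bond by ring-closing olefin metathesis and sets out from 2 and 9. Aldehyde 2 is methylenated with Ph3P=CH2 (2.2 equiv, THF, 0 °C) to 2-hydroxy-4-(tosyloxy)styrene F1. Its phenol is alkylated with 9 (K2CO3, acetone, rt) to the aryloxy ketone F2. A second methylenation of the ketone (Ph3P=CH2, THF, 0 °C → rt) gives the diene F3. Second-generation Grubbs catalyst, RuCl2(=CHPh)(PCy3)(H2IMes), in toluene at 80 °C then closes the pyran ring with loss of ethylene, and the route is rejoined at 11.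

Step 9. The 2'-methoxy group twists ring B out of the alkene plane and crowds the trisubstituted C3=C4 bond, so the hydrogenation may stall or discriminate the faces poorly. The fallback sets out from 11 and sets C3 by dynamic kinetic resolution instead. Hydroboration–oxidation (BH3·THF; then NaBO3, THF/H2O) gives the racemic trans-isoflavan-4-ol F4, and Dess–Martin periodinane oxidises it to the racemic isoflavanone F5, whose C3–H is labile. Asymmetric transfer hydrogenation with RuCl[TsDPEN](p-cymene) in HCO2H/Et3N reduces the ketone while C3 equilibrates, and with the appropriate catalyst antipode should give the cis-(3S,4S)-isoflavan-4-ol F6. Hydrogenolysis (H2, Pd(OH)2/C, EtOH/AcOH) removes the benzylic C4 hydroxyl and the benzyl ether together, and the route is rejoined at 13.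

Step 12. At 190 °C the rearranged ortho-(1,1-dimethylallyl)phenol may react on (abnormal Claisen isomerisation of the side chain, addition of the phenol to the vinyl group), or the prenyl ether may simply fragment. The fallback sets out from 13 and forms the aryl–C bond by cross-coupling. NBS (MeCN, 0 °C) brominates C5', the only free position ortho to the 4'-OH, to give the bromophenol F7. A Suzuki–Miyaura coupling with 3-methylbut-2-enylboronic acid pinacol ester (Pd(OAc)2, a bulky biaryl dialkylphosphine chosen for the branched, γ-coupled isomer, K3PO4, THF/H2O, 40 °C) installs the 2-methylbut-3-en-2-yl group, and the route is rejoined at 15.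

Further compounds
F1 | step 8 | 2-hydroxy-4-(tosyloxy)styrene | C=Cc1ccc(OS(=O)(=O)c2ccc(C)cc2)cc1O
F2 | step 8 | 1-[4-(benzyloxy)-2-methoxy-3-(tosyloxy)phenyl]-2-[5-(tosyloxy)-2-vinylphenoxy]ethan-1-one | C=Cc1ccc(OS(=O)(=O)c2ccc(C)cc2)cc1OCC(=O)c1ccc(OCc2ccccc2)c(OS(=O)(=O)c2ccc(C)cc2)c1OC
F3 | step 8 | 2-{[2-(4-(benzyloxy)-2-methoxy-3-(tosyloxy)phenyl)prop-2-enyl]oxy}-4-(tosyloxy)styrene | C=Cc1ccc(OS(=O)(=O)c2ccc(C)cc2)cc1OCC(=C)c1ccc(OCc2ccccc2)c(OS(=O)(=O)c2ccc(C)cc2)c1OC
F4 | step 9 | racemic trans-7-(tosyloxy)-3-[4-(benzyloxy)-2-methoxy-3-(tosyloxy)phenyl]chroman-4-ol (the 3S,4R enantiomer is drawn) | c1cc([C@H]2COc3cc(OS(=O)(=O)c4ccc(C)cc4)ccc3[C@@H]2O)c(OC)c(OS(=O)(=O)c2ccc(C)cc2)c1OCc1ccccc1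
F5 | step 9 | racemic 7-(tosyloxy)-3-[4-(benzyloxy)-2-methoxy-3-(tosyloxy)phenyl]chroman-4-one (C3 configurationally labile) | Cc1ccc(cc1)S(=O)(=O)Oc1ccc2C(=O)C(COc2c1)c1ccc(OCc2ccccc2)c(OS(=O)(=O)c2ccc(C)cc2)c1OC
F6 | step 9 | cis-(3S,4S)-7-(tosyloxy)-3-[4-(benzyloxy)-2-methoxy-3-(tosyloxy)phenyl]chroman-4-ol | c1cc([C@H]2COc3cc(OS(=O)(=O)c4ccc(C)cc4)ccc3[C@H]2O)c(OC)c(OS(=O)(=O)c2ccc(C)cc2)c1OCc1ccccc1
F7 | step 12 | (3S)-7-(tosyloxy)-3-[5-bromo-4-hydroxy-2-methoxy-3-(tosyloxy)phenyl]chroman | Brc1cc([C@H]2COc3cc(OS(=O)(=O)c4ccc(C)cc4)ccc3C2)c(OC)c(OS(=O)(=O)c2ccc(C)cc2)c1O
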